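**Retrosynthetic overview**

- Target ⇐ hydrogenolysis of its tri-O-benzyl ether.
- Tri-O-benzyl trans-isoflavan-4-ol ⇐ C4–O bond formation: CuH-catalysed enantioselective syn hydro-acyloxylation of the achiral isoflav-3-ene (H to C3, O to C4), which sets both stereocentres in one step.
- Isoflav-3-ene ⇐ pyran ring, the only ring built (rings A and B are bought as arenes): O1–C2 etherification, then intramolecular Wittig closure of C3=C4, between a ring A (2-hydroxybenzyl)phosphonium salt and a ring B phenacyl bromide.
- Ring A salt ⇐ 2,4-dihydroxy-5-methoxybenzaldehyde; ring B bromide ⇐ 2'-hydroxy-3',4'-dimethoxyacetophenone, whose C5'–O bond comes from an Elbs oxidation.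

Assumption: the (S)-ligand in step 8 is written by analogy with the facial preference of this catalyst for beta-substituted styrenes; the sense must be confirmed on the first run, and the (R)-ligand gives the antipode.

**Step 1**
Reactants: 1 2,4-dihydroxy-5-methoxybenzaldehyde
Product: 2 4-(benzyloxy)-2-hydroxy-5-methoxybenzaldehyde
Conditions: BnBr (1.05 equiv), NaHCO3, MeCN, 80 °C
Reagents that add atoms: benzyl bromide, BrCc1ccccc1
Why: Williamson etherification; the 4-OH is the more acidic, non-chelated phenol (the 2-OH is hydrogen-bonded to the aldehyde), so a weak base alkylates it selectively.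

**Step 2**
Reactants: 2 4-(benzyloxy)-2-hydroxy-5-methoxybenzaldehyde
Product: 3 5-(benzyloxy)-2-(hydroxymethyl)-4-methoxyphenol
Conditions: NaBH4, THF–MeOH, 0 °C
Reagents that add atoms: none
Why: Borohydride reduction of the aldehyde to the salicyl alcohol; nothing else in the molecule is reducible.

**Step 3**
Reactants: 3 5-(benzyloxy)-2-(hydroxymethyl)-4-methoxyphenol
Product: 4 [4-(benzyloxy)-2-hydroxy-5-methoxybenzyl]triphenylphosphonium bromide
Conditions: PPh3·HBr, MeCN, 80 °C
Reagents that add atoms: triphenylphosphine hydrobromide, [Br-].[PH+](c1ccccc1)(c1ccccc1)c1ccccc1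
Why: Phosphonium salt formation; the electron-rich salicyl alcohol loses water under mild acid to an o-quinone methide/benzylic cation that PPh3 traps, and the aryl benzyl ether survives.

**Step 4**
Reactants: 5 1-(2-hydroxy-3,4-dimethoxyphenyl)ethanone
Product: 7 1-(2,5-dihydroxy-3,4-dimethoxyphenyl)ethanone, via potassium aryl sulfate 6 (not isolated)
Conditions: K2S2O8, aq KOH, 0 → 25 °C; then aq HCl, 80 °C
Reagents that add atoms: potassium peroxodisulfate, [K+].[K+].[O-]S(=O)(=O)OOS(=O)(=O)[O-]
Why: Elbs persulfate oxidation (C–O bond formation); the phenolate attacks a peroxide oxygen through its para carbon, the only free ortho/para position (C5), and acid hydrolyses the aryl sulfate to the hydroquinone.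

**Step 5**
Reactants: 7 1-(2,5-dihydroxy-3,4-dimethoxyphenyl)ethanone
Product: 8 1-[2,5-bis(benzyloxy)-3,4-dimethoxyphenyl]ethanone
Conditions: BnBr (2.5 equiv), K2CO3, DMF, 70 °C, under N2
Reagents that add atoms: benzyl bromide, BrCc1ccccc1
Why: Double Williamson etherification; warm DMF also alkylates the chelated 2-OH, and exclusion of air protects the hydroquinone until it is capped.

**Step 6**
Reactants: 8 1-[2,5-bis(benzyloxy)-3,4-dimethoxyphenyl]ethanone
Product: 9 1-[2,5-bis(benzyloxy)-3,4-dimethoxyphenyl]-2-bromoethanone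
Conditions: CuBr2 (2 equiv), EtOAc–CHCl3, reflux
Reagents that add atoms: copper dibromide CuBr2, [Cu+2].[Br-].[Br-]
Why: Heterogeneous alpha-bromination of an aryl methyl ketone through its enol; this reagent brominates the enol in preference to an electron-rich arene.

**Step 7**
Reactants: 4 [4-(benzyloxy)-2-hydroxy-5-methoxybenzyl]triphenylphosphonium bromide; 9 1-[2,5-bis(benzyloxy)-3,4-dimethoxyphenyl]-2-bromoethanone
Product: 11 7-(benzyloxy)-3-[2,5-bis(benzyloxy)-3,4-dimethoxyphenyl]-6-methoxy-2H-chromene, via aryloxyketone phosphonium bromide 10 (not isolated)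
Conditions: t-BuOK (1.0 equiv), DMF, 0 °C; then 9, 25 °C; then t-BuOK (1.1 equiv), 0 → 25 °C
Reagents that add atoms: none
Why: Williamson O-alkylation of the phosphonium phenolate (O1–C2 bond), then intramolecular Wittig olefination of the aryl ketone by the benzylic ylide, closes the pyran ring as the C3=C4 alkene.

**Step 8**
Reactants: 11 7-(benzyloxy)-3-[2,5-bis(benzyloxy)-3,4-dimethoxyphenyl]-6-methoxy-2H-chromene
Product: 13 (3S,4R)-7-(benzyloxy)-3-[2,5-bis(benzyloxy)-3,4-dimethoxyphenyl]-6-methoxychroman-4-ol, via C4 benzoate 12 (not isolated)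
Conditions: Cu(OAc)2 (8 mol%), (S)-DTBM-SEGPHOS (9 mol%), (MeO)2MeSiH (3 equiv), THF, 40 °C, (PhCO2)2 (1.6 equiv, dried) by syringe pump over 10 h; then K2CO3, MeOH, 25 °C
Reagents that add atoms: dibenzoyl peroxide, O=C(OOC(=O)c1ccccc1)c1ccccc1
Why: Proposed new method: catalytic enantioselective anti-Markovnikov hydro-acyloxylation; the DTBM-SEGPHOS-ligated CuH adds syn across C3=C4 of this beta,beta-disubstituted styrene (H to the fully substituted C3, Cu to the less hindered benzylic C4), which is the enantio-determining event and fixes C3 and C4 together; the benzylic alkylcopper then attacks the O–O bond of the peroxide (oxidative addition at monovalent copper, C–O reductive elimination from trivalent copper with retention, and even a radical rebound would place the benzoate trans to the 3-aryl group), so O at C4 and H at C3 are cis and aryl/O trans, giving (3S,4R); CuO2CPh is returned to CuH by the silane, and the peroxide is dosed slowly so that it meets the alkylcopper resting state and not CuH; the closest known reaction type is CuH-catalysed hydroamination of styrenes with O-benzoylhydroxylamines, with the N–O electrophile replaced by an O–O electrophile; basic methanolysis then frees the alcohol, which is recrystallised to raise the ee.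

**Step 9**
Reactants: 13 (3S,4R)-7-(benzyloxy)-3-[2,5-bis(benzyloxy)-3,4-dimethoxyphenyl]-6-methoxychroman-4-ol
Product: 14 (3S,4R)-3-(2,5-dihydroxy-3,4-dimethoxyphenyl)-6-methoxychromane-4,7-diol
Conditions: H2 (1 atm), 10% Pd/C, EtOAc–MeOH, 25 °C; filtration and evaporation under Ar
Reagents that add atoms: none
Why: Hydrogenolysis of three aryl benzyl ethers; under neutral conditions these cleave faster than the secondary benzylic C4–OH, and the absence of acid keeps the 2'-OH from closing onto C4 and leaves both stereocentres untouched.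

**Compound list**

1 | 2,4-dihydroxy-5-methoxybenzaldehyde | O=Cc1cc(OC)c(O)cc1O | starting material
2 | 4-(benzyloxy)-2-hydroxy-5-methoxybenzaldehyde | O=Cc1cc(OC)c(OCc2ccccc2)cc1O | intermediate
3 | 5-(benzyloxy)-2-(hydroxymethyl)-4-methoxyphenol | OCc1cc(OC)c(OCc2ccccc2)cc1O | intermediate
4 | [4-(benzyloxy)-2-hydroxy-5-methoxybenzyl]triphenylphosphonium bromide | [Br-].Oc1cc(OCc2ccccc2)c(OC)cc1C[P+](c1ccccc1)(c1ccccc1)c1ccccc1 | intermediate
5 | 1-(2-hydroxy-3,4-dimethoxyphenyl)ethanone | CC(=O)c1ccc(OC)c(OC)c1O | starting material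
6 | potassium 5-acetyl-4-hydroxy-2,3-dimethoxyphenyl sulfate | [K+].CC(=O)c1cc(OS(=O)(=O)[O-])c(OC)c(OC)c1O | intermediate
7 | 1-(2,5-dihydroxy-3,4-dimethoxyphenyl)ethanone | CC(=O)c1cc(O)c(OC)c(OC)c1O | intermediate
8 | 1-[2,5-bis(benzyloxy)-3,4-dimethoxyphenyl]ethanone | CC(=O)c1cc(OCc2ccccc2)c(OC)c(OC)c1OCc1ccccc1 | intermediate
9 | 1-[2,5-bis(benzyloxy)-3,4-dimethoxyphenyl]-2-bromoethanone | BrCC(=O)c1cc(OCc2ccccc2)c(OC)c(OC)c1OCc1ccccc1 | intermediate
10 | {4-(benzyloxy)-2-[2-(2,5-bis(benzyloxy)-3,4-dimethoxyphenyl)-2-oxoethoxy]-5-methoxybenzyl}triphenylphosphonium bromide | [Br-].COc1cc(C[P+](c2ccccc2)(c2ccccc2)c2ccccc2)c(OCC(=O)c2cc(OCc3ccccc3)c(OC)c(OC)c2OCc2ccccc2)cc1OCc1ccccc1 | intermediate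
11 | 7-(benzyloxy)-3-[2,5-bis(benzyloxy)-3,4-dimethoxyphenyl]-6-methoxy-2H-chromene | COc1cc2C=C(COc2cc1OCc1ccccc1)c1cc(OCc2ccccc2)c(OC)c(OC)c1OCc1ccccc1 | intermediate
12 | (3S,4R)-7-(benzyloxy)-3-[2,5-bis(benzyloxy)-3,4-dimethoxyphenyl]-6-methoxychroman-4-yl benzoate | COc1cc2c(cc1OCc1ccccc1)OC[C@H](c1cc(OCc3ccccc3)c(OC)c(OC)c1OCc1ccccc1)[C@H]2OC(=O)c1ccccc1 | intermediate
13 | (3S,4R)-7-(benzyloxy)-3-[2,5-bis(benzyloxy)-3,4-dimethoxyphenyl]-6-methoxychroman-4-ol | COc1cc2c(cc1OCc1ccccc1)OC[C@H](c1cc(OCc3ccccc3)c(OC)c(OC)c1OCc1ccccc1)[C@H]2O | intermediate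
14 | (3S,4R)-3-(2,5-dihydroxy-3,4-dimethoxyphenyl)-6-methoxychromane-4,7-diol | COc1cc2c(cc1O)OC[C@H](c1cc(O)c(OC)c(OC)c1O)[C@H]2O | target

**Step count**

Total steps: 9. Longest linear sequence: 6 (steps 1, 2, 3, 7, 8, 9, or equally steps 4, 5, 6, 7, 8, 9).

**Steps most likely to fail, with fallbacks**

Step 8 (the proposed new hydro-acyloxylation). The risks are that CuH reduces the peroxide faster than it adds to the hindered alkene, that the phosphine is oxidised, or that the ee is low. The fallback uses known chemistry and sets out from 11. Asymmetric hydroboration with monoisopinocampheylborane (IpcBH2 made from (+)-alpha-pinene, THF, −25 °C) is the classical reagent-controlled syn hydroboration of trisubstituted aryl cycloalkenes. It places boron on C4 and hydrogen on C3 and gives the dialkylborane (isopinocampheyl)[trans-7-(benzyloxy)-3-(2,5-bis(benzyloxy)-3,4-dimethoxyphenyl)-6-methoxychroman-4-yl]borane F1. Oxidation in the same flask (NaOH, H2O2, 0 → 25 °C) proceeds with retention and comes back to the route at 13. The pinene antipode is chosen by analogy with the reagent that gives (1S,2R)-trans-2-arylcycloalkanols; this choice must be confirmed on the first run.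

Step 7 (etherification/Wittig annulation). The risks are C-alkylation of the ylide or a sluggish olefination of the hindered aryl ketone. The fallback sets out from 2 and 9. Alkylation of the salicylaldehyde phenol with the phenacyl bromide (K2CO3, acetone, 25 °C, kept cold enough to avoid aldol closure to a benzofuran) gives the keto aldehyde 4-(benzyloxy)-2-{2-[2,5-bis(benzyloxy)-3,4-dimethoxyphenyl]-2-oxoethoxy}-5-methoxybenzaldehyde F2. Intramolecular McMurry coupling with low-valent titanium (TiCl4, Zn, pyridine, THF, reflux) then joins the two carbonyl carbons as C3=C4 and comes back to the route at 11. This removes steps 2 and 3 from the sequence.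

Step 4 (Elbs oxidation). The risk is a low yield (typically about a third) with over-oxidation. The fallback sets out from 5. Duff formylation (hexamethylenetetramine, CF3CO2H, 80 °C) occurs at the only free para position and gives 5-acetyl-4-hydroxy-2,3-dimethoxybenzaldehyde F3. Dakin oxidation of this p-hydroxybenzaldehyde (H2O2, aq NaOH, 0 °C; the aldehyde reacts well before the o-hydroxy ketone) then comes back to the route at 7.

**Further compounds**

F1 | step 8 | (isopinocampheyl)[trans-7-(benzyloxy)-3-(2,5-bis(benzyloxy)-3,4-dimethoxyphenyl)-6-methoxychroman-4-yl]borane, C3/C4 configured as in 13 | C[C@H]1[C@H](B[C@H]2c3cc(OC)c(OCc4ccccc4)cc3OC[C@@H]2c2cc(OCc3ccccc3)c(OC)c(OC)c2OCc2ccccc2)C[C@@H]2C[C@H]1C2(C)C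
F2 | step 7 | 4-(benzyloxy)-2-{2-[2,5-bis(benzyloxy)-3,4-dimethoxyphenyl]-2-oxoethoxy}-5-methoxybenzaldehyde | O=Cc1cc(OC)c(OCc2ccccc2)cc1OCC(=O)c1cc(OCc2ccccc2)c(OC)c(OC)c1OCc1ccccc1
F3 | step 4 | 5-acetyl-4-hydroxy-2,3-dimethoxybenzaldehyde | CC(=O)c1cc(C=O)c(OC)c(OC)c1O
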